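**Assumption:** levopimaric acid (the principal resin acid of pine oleoresin) and (R)-methyl hydrogen 3-methylglutarate are taken as purchasable; atoms are numbered as in labdane (C1–C20) throughout.

## Retrosynthetic overview

- Target ⇐ C15,C18-dimethyl diester, by saponification of the unhindered C15 ester only (the C18 ester on quaternary C4 is inert).
- C11–C12 bond ⇐ light-driven nickel/iridium doubly decarboxylative union of a bicyclic acid (C1–C11, C17–C20 plus a sacrificial carboxyl carbon) with (R)-methyl hydrogen 3-methylglutarate (C12–C16, carries C13).
- C8=C17 ⇐ Wittig methylenation of an 8-ketone.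
- 8-Keto acid ⇐ exhaustive ozonolysis of methyl levopimarate, which excises C13, C14 and the isopropyl group of ring C.
- No ring is formed: rings A and B with C4, C5, C9 and C10 are bought intact in levopimaric acid; ring C is opened.

## Route

Step 1
Reactants: 1 levopimaric acid
Product: 2 methyl levopimarate (methyl abieta-8(14),12-dien-18-oate; ring stereocentres as in 1)
Conditions: MeI, K2CO3, DMF, 20 °C, Ar, dark
Reagents that add atoms: iodomethane, CI
Why: SN2 O-alkylation of the carboxylate (Williamson-type esterification) avoids the acid and heat that isomerise the homoannular diene, and no stereocentre is touched.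

Step 2
Reactants: 2 methyl levopimarate
Product: 4 18-methoxy-8,18-dioxo-13,14,15,16,17-pentanorlabdan-12-oic acid (8-ketone; 9β-CH2CO2H; 9α-H), via keto aldehyde 3 (not isolated)
Conditions: O3, CH2Cl2/MeOH 4:1, −78 °C; Me2S, −78 → 20 °C; evaporate; NaClO2, NaH2PO4, 2-methyl-2-butene, t-BuOH/H2O, 20 °C
Reagents that add atoms: ozone, [O-][O+]=O; sodium chlorite, [Na+].[O-]Cl=O
Why: Criegee ozonolysis of both ring C double bonds (C8=C14 and C12=C13) leaves C8 as a ketone and C12 as an aldehyde, and Pinnick oxidation then takes the aldehyde to the acid without touching the ketone or the hindered ester; C9 keeps its bought, thermodynamically preferred equatorial configuration.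

Step 3
Reactants: 4 18-methoxy-8,18-dioxo-13,14,15,16,17-pentanorlabdan-12-oic acid
Product: 5 18-methoxy-18-oxo-13,14,15,16-tetranorlabd-8(17)-en-12-oic acid (exocyclic C8=CH2; 9β-CH2CO2H)
Conditions: Ph3PCH3Br (4 equiv), KOtBu (4.5 equiv), THF, 0 → 65 °C; then 1 M HCl
Reagents that add atoms: methyltriphenylphosphonium bromide, C[P+](c1ccccc1)(c1ccccc1)c1ccccc1.[Br-]
Why: Wittig methylenation of the hindered 8-ketone with excess ylide, the acid being masked as its potassium carboxylate; any enolisation towards C9 is reversible and returns the more stable equatorial 9β side chain, so the bought configuration is kept.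

Step 4
Reactants: 5 18-methoxy-18-oxo-13,14,15,16-tetranorlabd-8(17)-en-12-oic acid; 6 (R)-methyl hydrogen 3-methylglutarate (3 equiv)
Product: 8 dimethyl (13R)-labd-8(17)-ene-15,18-dioate, via N-acyloxyphthalimide 7 (not isolated)
Conditions: N-hydroxyphthalimide (1.05 equiv), N,N′-diisopropylcarbodiimide (1.05 equiv), CH2Cl2, 20 °C; evaporate; then 6, Cs2CO3 (20 mol%), Ir[dF(CF3)ppy]2(dtbbpy)PF6 (2 mol%), NiCl2(dme) (10 mol%), 4,4′-dimethoxy-2,2′-bipyridine (12 mol%), MeCN, 450 nm LEDs, 25 °C, Ar
Reagents that add atoms: none
Why: Proposed new method: a redox-neutral, doubly decarboxylative C(sp3)–C(sp3) cross-coupling of a free acid with a redox-active ester under nickel/iridium dual photocatalysis, which to my knowledge has not been described for two unactivated primary alkyl partners; the photoexcited trivalent iridium complex oxidises the carboxylate of 6 (loss of CO2 gives the primary C12 radical), the divalent iridium so formed returns the electron to nickel, low-valent (zerovalent or monovalent) nickel–bipyridine reduces ester 7 (loss of CO2 and of phthalimide anion, which serves as the base that forms the next carboxylate) and holds the C11 alkyl group, and capture of the C12 radical gives a trivalent dialkylnickel species that reductively eliminates the C11–C12 bond; cross-selectivity is expected because each reduction of the ester is paired with one oxidation of the acid and because nickel activates only the ester; C13 is never a radical site and is carried over from 6 unchanged; the closest known reactions are the nickel/photoredox decarboxylative coupling of carboxylic acids with alkyl halides and the nickel-catalysed reductive couplings of N-acyloxyphthalimides.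

Step 5
Reactants: 8 dimethyl (13R)-labd-8(17)-ene-15,18-dioate
Product: 9 (13R)-18-methoxy-18-oxolabd-8(17)-en-15-oic acid (target)
Conditions: LiOH·H2O (3 equiv), THF/MeOH/H2O 3:1:1, 20 °C; then 1 M HCl to pH 3
Reagents that add atoms: lithium hydroxide, [Li+].[OH-]
Why: Chemoselective saponification (acyl–oxygen cleavage by hydroxide) of the primary C15 methyl ester; the neopentyl-type C18 methyl ester on quaternary C4 does not react at room temperature, and no stereocentre is affected.

## Compound list

1 | levopimaric acid, abieta-8(14),12-dien-18-oic acid, (1R,4aR,4bS,10aR); 4α-CO2H, 4β-CH3, 5α-H, 9α-H, 10β-CH3 | CC(C)C1=CC[C@H]2C(=C1)CC[C@@H]1[C@]2(C)CCC[C@@]1(C)C(=O)O | starting material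
2 | methyl levopimarate, methyl abieta-8(14),12-dien-18-oate; stereocentres as in 1 | CC(C)C1=CC[C@H]2C(=C1)CC[C@@H]1[C@]2(C)CCC[C@@]1(C)C(=O)OC | intermediate
3 | methyl 8,12-dioxo-13,14,15,16,17-pentanorlabdan-18-oate (keto aldehyde); trans-decalin, 4α-CO2Me, 4β-CH3, 5α-H, 10β-CH3, 9α-H, 9β-CH2CHO | O=C1CC[C@@H]2[C@](C)(CCC[C@@]2(C)C(=O)OC)[C@H]1CC=O | intermediate
4 | 18-methoxy-8,18-dioxo-13,14,15,16,17-pentanorlabdan-12-oic acid (keto acid); as 3 with 9β-CH2CO2H | O=C1CC[C@@H]2[C@](C)(CCC[C@@]2(C)C(=O)OC)[C@H]1CC(=O)O | intermediate
5 | 18-methoxy-18-oxo-13,14,15,16-tetranorlabd-8(17)-en-12-oic acid; as 4 with exocyclic C8=CH2 | C=C1CC[C@@H]2[C@](C)(CCC[C@@]2(C)C(=O)OC)[C@H]1CC(=O)O | intermediate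
6 | (R)-methyl hydrogen 3-methylglutarate, (3R)-5-methoxy-3-methyl-5-oxopentanoic acid | OC(=O)C[C@@H](C)CC(=O)OC | starting material
7 | 1,3-dioxoisoindolin-2-yl ester (N-acyloxyphthalimide) of acid 5 | C=C1CC[C@@H]2[C@](C)(CCC[C@@]2(C)C(=O)OC)[C@H]1CC(=O)ON1C(=O)c2ccccc2C1=O | intermediate
8 | dimethyl (13R)-labd-8(17)-ene-15,18-dioate; 4α-CO2Me, 4β-CH3, 5α-H, 9α-H, 10β-CH3 | C=C1CC[C@@H]2[C@](C)(CCC[C@@]2(C)C(=O)OC)[C@H]1CC[C@@H](C)CC(=O)OC | intermediate
9 | (13R)-18-methoxy-18-oxolabd-8(17)-en-15-oic acid, (3R)-5-[(1S,4aR,5R,8aR)-5-(methoxycarbonyl)-5,8a-dimethyl-2-methylidenedecahydronaphthalen-1-yl]-3-methylpentanoic acid | C=C1CC[C@@H]2[C@](C)(CCC[C@@]2(C)C(=O)OC)[C@H]1CC[C@@H](C)CC(=O)O | target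

## Step count and risks

Total step count: 5. Longest linear sequence: 5 steps (1 → 9); compound 6 is bought.

The three steps most likely to fail:

**Step 4, the proposed new coupling.** The carboxylate of 6 may exchange acyl groups with ester 7 and scramble the partners. Divalent iridium may reduce 7 directly and give the simply decarboxylated hydrocarbon. The homoallylic C11 radical or its nickel alkyl may rearrange or undergo β-hydride elimination. The fallback is known chemistry and changes the way the radicals are made: a mixed Kolbe electrolysis. It sets out from acid 5 and half ester 6 (6 to 8 equiv), in MeOH with 5–10% neutralisation by KOH, at a smooth Pt anode in an undivided cell, about 150 mA cm−2, 40 °C. Anodic decarboxylation of both carboxylates and radical–radical combination at the electrode give diester 8 directly, where the route is rejoined; the symmetrical by-products are removed by chromatography. This fallback makes no compound outside the list (F0).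

**Step 3, the Wittig methylenation.** The 8-ketone is hindered by the C9 substituent and C10, is enolisable, and carries a carboxylate that may limit solubility, so conversion may stall. The fallback changes both the order of events and the type of olefination. It sets out from keto acid 4, which is coupled with 6 by mixed Kolbe electrolysis (conditions as above; γ-keto acids are established Kolbe substrates) to give dimethyl (13R)-8-oxo-17-norlabdane-15,18-dioate F1. The ketone of this diester is then methylenated with the non-basic Lombardo reagent (Zn, CH2Br2, TiCl4, THF/CH2Cl2, 0 → 20 °C), which tolerates both esters and does not enolise C9. This gives 8, where the route is rejoined; compound 5 and step 4 are bypassed.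

**Step 2, the double ozonolysis.** The air-sensitive diene 2 may degrade, the enone formed after the first cleavage reacts slowly with ozone, and peroxidic intermediates may over-oxidise. The fallback replaces ozone and the separate aldehyde oxidation by a metal-oxo cleavage: RuCl3·xH2O (3 mol%) and NaIO4 (8 equiv) in EtOAc/MeCN/H2O, 0 → 20 °C. The RuO4 formed in the flask cleaves both double bonds by cycloaddition and delivers the ketone and the acid in one operation. It sets out from 2 and comes back to the route at keto acid 4, bypassing 3; it makes no compound outside the list (F0).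

## Further compounds

F0 | step 4 | none | none
F1 | step 3 | dimethyl (13R)-8-oxo-17-norlabdane-15,18-dioate | O=C1CC[C@@H]2[C@](C)(CCC[C@@]2(C)C(=O)OC)[C@H]1CC[C@@H](C)CC(=O)OC
F0 | step 2 | none | none
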